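**Retrosynthetic overview**

1. The C3 ester is made last-but-three from the equatorial 3α-alcohol and (2E,5R)-5-(angeloyloxy)hex-2-enoic acid [(R)-pent-4-en-2-ol, angelic acid, acrylic acid]; the C8 ketone and the C9 hydroxyl are then unveiled from a C8/C9 bis-silyl ether, so the α-isopropenyl ketone never meets base.
2. Ring B is closed at C9–C10 by an intramolecular vinylogous Mukaiyama aldol addition. The feature that allows it: the C3 oxygen of ring A is 1,4 to C10 through C2 and C1, so at the ketone level ring A becomes a 1-silyloxy-1,3-diene (C3=C2–C1=C10) with C10 as the γ-carbon, while C9 of the C8/C9 ketol, with C8 held one oxidation level lower, is an α-silyloxy aldehyde.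
3. The C7–C8 bond and the isopropenyl group come from one catalytic asymmetric glyoxylate–ene reaction on a prenyl group at C5.
4. Ring A (C3, C4, C5) comes from (R)-4-silyloxycyclohexenone by α-methylation, anti cuprate addition and anti prenylation; the ketone used for this is then deleted (enol triflate, reduction) to leave the C1=C10 alkene.
5. Order of ring formation: ring A is present from the start; ring B is formed in step 11.

Key step: step 11

Remark on naming: the decalins are named as eremophilanes (ring A = C1–C5, C10; ring B = C5–C10; methyls on C4 and C5; isopropenyl C11–C13 on C7); α/β refer to the usual drawing with the C5 methyl β, and all decalins carry 4β,5β-dimethyl and 7β-isopropenyl groups.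
Remark on the chemistry: enone 1 is taken as a catalogue compound; in step 8 the (R,R)-ligand is assumed to give the 2R carbinol and the usual exo transition state the 3R centre (the antipodal ligand is used if the sense is opposite); the C8 configuration drawn is erased in step 17.

**Route**

Step 1
Reactants: 1 (R)-4-[(tert-butyldimethylsilyl)oxy]cyclohex-2-en-1-one
Product: 2 (R)-4-[(tert-butyldimethylsilyl)oxy]-2-iodocyclohex-2-en-1-one
Conditions: I2, pyridine, CH2Cl2, 0 °C to rt
Reagents that add atoms: iodine, [I][I]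
Why: Amine-mediated α-iodination of an enone (conjugate addition of pyridine, iodination of the enolate, elimination) is standard for cyclohexenones and leaves the silyloxy stereocentre untouched.

Step 2
Reactants: 2 (R)-4-[(tert-butyldimethylsilyl)oxy]-2-iodocyclohex-2-en-1-one
Product: 3 (R)-4-[(tert-butyldimethylsilyl)oxy]-2-methylcyclohex-2-en-1-one
Conditions: Me4Sn, Pd2(dba)3 (cat.), AsPh3, CuI (cat.), NMP, 60 °C
Reagents that add atoms: tetramethylstannane, C[Sn](C)(C)C
Why: Stille cross-coupling of an α-iodoenone with Me4Sn is a close-precedented way to 2-methyl enones and does not touch the allylic silyl ether.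

Step 3
Reactants: 3 (R)-4-[(tert-butyldimethylsilyl)oxy]-2-methylcyclohex-2-en-1-one; 4 1-bromo-3-methylbut-2-ene (prenyl bromide)
Product: 6 (2R,3R,4R)-4-[(tert-butyldimethylsilyl)oxy]-2,3-dimethyl-2-(3-methylbut-2-en-1-yl)cyclohexan-1-one, via lithium enolate 5 (not isolated)
Conditions: Me2CuLi (from MeLi and CuI), Et2O, −78 to −20 °C; then 4, HMPA, THF, −20 °C to rt
Reagents that add atoms: lithium dimethylcuprate, [Li+].C[Cu-]C
Why: Cuprate conjugate addition–enolate alkylation: Me2CuLi should add anti to the γ-silyloxy group, and the regiospecific enolate 5, whose new methyl is pseudoaxial because of A(1,2) strain, should be prenylated axially on the opposite face, which places the two methyl groups cis (future C4 and C5).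

Step 4
Reactants: 6 (2R,3R,4R)-4-[(tert-butyldimethylsilyl)oxy]-2,3-dimethyl-2-(3-methylbut-2-en-1-yl)cyclohexan-1-one
Product: 8 (4R,5R,6R)-4-[(tert-butyldimethylsilyl)oxy]-5,6-dimethyl-6-(3-methylbut-2-en-1-yl)cyclohex-1-en-1-yl trifluoromethanesulfonate, via potassium enolate 7 (not isolated)
Conditions: KN(SiMe3)2, THF, −78 °C; then PhNTf2, −78 to 0 °C
Reagents that add atoms: N-phenylbis(trifluoromethanesulfonimide), O=S(=O)(N(c1ccccc1)S(=O)(=O)C(F)(F)F)C(F)(F)F
Why: Only one α-carbon bears hydrogen (the other is quaternary), so deprotonation and O-sulfonylation give a single enol triflate (standard vinyl triflate formation).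

Step 5
Reactants: 8 (4R,5R,6R)-4-[(tert-butyldimethylsilyl)oxy]-5,6-dimethyl-6-(3-methylbut-2-en-1-yl)cyclohex-1-en-1-yl trifluoromethanesulfonate
Product: 9 tert-butyl{[(1R,5S,6R)-5,6-dimethyl-5-(3-methylbut-2-en-1-yl)cyclohex-3-en-1-yl]oxy}dimethylsilane
Conditions: Pd(OAc)2 (cat.), PPh3, HCO2H, n-Bu3N, DMF, 60 °C
Reagents that add atoms: none
Why: Palladium-catalysed formate reduction of a vinyl triflate (oxidative addition to zerovalent palladium, formate-to-hydride exchange with loss of CO2, reductive elimination) deletes the ketone oxygen and leaves the ring alkene that becomes C1=C10, while the prenyl alkene and the silyl ether should be inert.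

Step 6
Reactants: 9 tert-butyl{[(1R,5S,6R)-5,6-dimethyl-5-(3-methylbut-2-en-1-yl)cyclohex-3-en-1-yl]oxy}dimethylsilane
Product: 10 (1R,5S,6R)-5,6-dimethyl-5-(3-methylbut-2-en-1-yl)cyclohex-3-en-1-ol
Conditions: n-Bu4NF, THF, 0 °C to rt
Reagents that add atoms: none
Why: Fluoride cleavage of a secondary silyl ether is a standard desilylation and touches nothing else in 9.

Step 7
Reactants: 10 (1R,5S,6R)-5,6-dimethyl-5-(3-methylbut-2-en-1-yl)cyclohex-3-en-1-ol
Product: 11 (5S,6R)-5,6-dimethyl-5-(3-methylbut-2-en-1-yl)cyclohex-3-en-1-one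
Conditions: Dess–Martin periodinane, pyridine, CH2Cl2, 0 °C
Reagents that add atoms: none
Why: Dess–Martin oxidation under pyridine buffering is mild enough to give the β,γ-unsaturated ketone without conjugation or epimerisation of the α-methyl centre.

Step 8
Reactants: 11 (5S,6R)-5,6-dimethyl-5-(3-methylbut-2-en-1-yl)cyclohex-3-en-1-one; 12 ethyl glyoxylate
Product: 13 ethyl (2R,3R)-3-{[(1S,6R)-1,6-dimethyl-5-oxocyclohex-2-en-1-yl]methyl}-2-hydroxy-4-methylpent-4-enoate
Conditions: 12 (excess), [Cu((R,R)-t-Bu-box)](SbF6)2 (10 mol %; t-Bu-box = 2,2′-(propane-2,2-diyl)bis(4-tert-butyl-4,5-dihydrooxazole)), CH2Cl2, 0 °C to rt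
Reagents that add atoms: none
Why: Glyoxylate–ene (carbonyl–ene) reaction catalysed by a chiral bis(oxazoline) complex of divalent copper: the prenyl alkene reacts at its less substituted carbon with transfer of a methyl hydrogen, which creates the C7–C8 bond and the isopropenyl group in one event; the copper chelate should fix the carbinol centre (2R) and the exo transition state should relay it to the allylic centre (3R, future C7), while the less nucleophilic ring alkene should stay untouched.

Step 9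
Reactants: 13 ethyl (2R,3R)-3-{[(1S,6R)-1,6-dimethyl-5-oxocyclohex-2-en-1-yl]methyl}-2-hydroxy-4-methylpent-4-enoate
Product: 15 ethyl (2R,3R)-3-{[(1S,6R)-5-[(tert-butyldimethylsilyl)oxy]-1,6-dimethylcyclohexa-2,4-dien-1-yl]methyl}-4-methyl-2-[(triethylsilyl)oxy]pent-4-enoate, via triethylsilyl ether 14 (not isolated)
Conditions: Et3SiCl, imidazole, CH2Cl2, 0 °C; then Et3N, t-BuMe2SiOTf, −78 to 0 °C
Reagents that add atoms: chlorotriethylsilane, CC[Si](CC)(CC)Cl; tert-butyldimethylsilyl trifluoromethanesulfonate, CC(C)(C)[Si](C)(C)OS(=O)(=O)C(F)(F)F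
Why: O-silylation of the alcohol, then soft enolisation of the ketone (silyl triflate/amine) through the doubly activated hydrogens between the carbonyl and the ring alkene should give only the linear 1-silyloxy-1,3-diene, which both masks the ketone for step 10 and arms ring A for step 11.

Step 10
Reactants: 15 ethyl (2R,3R)-3-{[(1S,6R)-5-[(tert-butyldimethylsilyl)oxy]-1,6-dimethylcyclohexa-2,4-dien-1-yl]methyl}-4-methyl-2-[(triethylsilyl)oxy]pent-4-enoate
Product: 16 (2R,3R)-3-{[(1S,6R)-5-[(tert-butyldimethylsilyl)oxy]-1,6-dimethylcyclohexa-2,4-dien-1-yl]methyl}-4-methyl-2-[(triethylsilyl)oxy]pent-4-enal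
Conditions: i-Bu2AlH, CH2Cl2, −78 °C; then MeOH, aq. potassium sodium tartrate (pH 7)
Reagents that add atoms: none
Why: Low-temperature i-Bu2AlH reduction of an α-silyloxy ester stops at the aldehyde through the chelated aluminium hemiacetal (standard ester-to-aldehyde reduction), and silyl enol ethers and alkenes are not reduced.

Step 11
Reactants: 16 (2R,3R)-3-{[(1S,6R)-5-[(tert-butyldimethylsilyl)oxy]-1,6-dimethylcyclohexa-2,4-dien-1-yl]methyl}-4-methyl-2-[(triethylsilyl)oxy]pent-4-enal
Product: 17 9β-[(tert-butyldimethylsilyl)oxy]-8α-[(triethylsilyl)oxy]-10βH-eremophila-1,11-dien-3-one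
Conditions: Tf2NH (5 mol %), CH2Cl2 (0.005 M), −78 °C; then pyridine
Reagents that add atoms: none
Why: Tf2NH protodesilylates a trace of 16 to give t-BuMe2SiNTf2, which activates the aldehyde at C9; the terminal carbon C10 of the silyl dienol ether adds to it, and silyl transfer from the resulting silyloxocarbenium ion to the new alkoxide gives the C9 silyl ether, restores the C1–C2 enone and regenerates the silyl Lewis acid (intramolecular vinylogous Mukaiyama aldol addition; the closest known type is the triflimide- or silyl-triflate-catalysed Mukaiyama aldol with silyl transfer, including its vinylogous and ring-forming variants). Ring B closes in a 6-(enolexo)-exo-trig mode. C10 is set by attack on the diene face opposite the pseudoaxial C5 methyl with the C6 tether pseudoequatorial, the only trajectory on which the three-atom tether reaches C10 axially, so C6 and C9 end up cis and the ring fusion is cis. C9 is set by a chair-like transition state in which the silylated carbonyl oxygen is equatorial, because an axial oxygen would be 1,3-diaxial to C4 of ring A; the isopropenyl group at C7 and the silyloxy group at C8 sit equatorial in the same chair. The step needs γ- over α-selectivity, secured by the tether (attack through C2 would need a bridged eight-membered ring), and chemoselectivity for the dienol ether over the isopropenyl alkene, secured by the much higher nucleophilicity of the silyloxydiene at −78 °C and by high dilution.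

Step 12
Reactants: 17 9β-[(tert-butyldimethylsilyl)oxy]-8α-[(triethylsilyl)oxy]-10βH-eremophila-1,11-dien-3-one
Product: 19 9β-[(tert-butyldimethylsilyl)oxy]-8α-[(triethylsilyl)oxy]-10βH-eremophil-11-en-3α-ol, via saturated ketone 18 (not isolated)
Conditions: Li, liquid NH3, THF, EtOH, −78 to −33 °C; then NH4Cl
Reagents that add atoms: none
Why: Dissolving-metal reduction takes the enone to the saturated ketone 18 and then to the thermodynamically favoured equatorial alcohol (3α, trans to the equatorial C4 methyl), while isolated alkenes and silyl ethers are inert to Li/NH3.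

Step 13
Reactants: 20 (R)-pent-4-en-2-ol; 21 angelic acid [(Z)-2-methylbut-2-enoic acid]
Product: 23 (R)-pent-4-en-2-yl (Z)-2-methylbut-2-enoate, via mixed anhydride 22 (not isolated)
Conditions: 21, 2,4,6-trichlorobenzoyl chloride, Et3N, toluene, rt; then 20, 80 °C
Reagents that add atoms: none
Why: Yamaguchi-type esterification through the mixed anhydride without a nucleophilic catalyst is the usual way to acylate a secondary alcohol with angelic acid without Z-to-E isomerisation, and the carbinol centre is not involved.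

Step 14
Reactants: 23 (R)-pent-4-en-2-yl (Z)-2-methylbut-2-enoate; 24 acrylic acid
Product: 25 (2E,5R)-5-{[(Z)-2-methylbut-2-enoyl]oxy}hex-2-enoic acid
Conditions: second-generation Hoveyda–Grubbs catalyst (5 mol %), CH2Cl2, 40 °C
Reagents that add atoms: none
Why: Olefin cross-metathesis of a terminal alkene with acrylic acid should give the E-enoic acid, and the trisubstituted conjugated angelate alkene does not take part.

Step 15
Reactants: 19 9β-[(tert-butyldimethylsilyl)oxy]-8α-[(triethylsilyl)oxy]-10βH-eremophil-11-en-3α-ol; 25 (2E,5R)-5-{[(Z)-2-methylbut-2-enoyl]oxy}hex-2-enoic acid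
Product: 27 9β-[(tert-butyldimethylsilyl)oxy]-8α-[(triethylsilyl)oxy]-10βH-eremophil-11-en-3α-yl (2E,5R)-5-{[(Z)-2-methylbut-2-enoyl]oxy}hex-2-enoate, via O-acylisourea 26 (not isolated)
Conditions: i-PrN=C=N-i-Pr, DMAP (cat.), CH2Cl2, 0 °C to rt
Reagents that add atoms: none
Why: Steglich esterification (carbodiimide activation, DMAP acyl transfer) of the only free hydroxyl, the equatorial C3 alcohol, with low temperature limiting γ-deprotonation of the activated enoate.

Step 16
Reactants: 27 9β-[(tert-butyldimethylsilyl)oxy]-8α-[(triethylsilyl)oxy]-10βH-eremophil-11-en-3α-yl (2E,5R)-5-{[(Z)-2-methylbut-2-enoyl]oxy}hex-2-enoate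
Product: 28 9β-[(tert-butyldimethylsilyl)oxy]-8α-hydroxy-10βH-eremophil-11-en-3α-yl (2E,5R)-5-{[(Z)-2-methylbut-2-enoyl]oxy}hex-2-enoate
Conditions: PPTS (cat.), MeOH–CH2Cl2, 0 °C
Reagents that add atoms: none
Why: Acid-catalysed methanolysis removes a triethylsilyl ether far faster than a hindered tert-butyldimethylsilyl ether (standard selective desilylation), so only the C8 hydroxyl is freed.

Step 17
Reactants: 28 9β-[(tert-butyldimethylsilyl)oxy]-8α-hydroxy-10βH-eremophil-11-en-3α-yl (2E,5R)-5-{[(Z)-2-methylbut-2-enoyl]oxy}hex-2-enoate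
Product: 29 9β-[(tert-butyldimethylsilyl)oxy]-8-oxo-10βH-eremophil-11-en-3α-yl (2E,5R)-5-{[(Z)-2-methylbut-2-enoyl]oxy}hex-2-enoate
Conditions: Dess–Martin periodinane, pyridine, CH2Cl2, 0 °C
Reagents that add atoms: none
Why: Dess–Martin oxidation under buffered, non-enolising conditions converts the C8 carbinol into the ketone without epimerising C7 or moving the isopropenyl alkene into conjugation.

Step 18
Reactants: 29 9β-[(tert-butyldimethylsilyl)oxy]-8-oxo-10βH-eremophil-11-en-3α-yl (2E,5R)-5-{[(Z)-2-methylbut-2-enoyl]oxy}hex-2-enoate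
Product: 30 9β-hydroxy-8-oxo-10βH-eremophil-11-en-3α-yl (2E,5R)-5-{[(Z)-2-methylbut-2-enoyl]oxy}hex-2-enoate (CNP0210874.1)
Conditions: HF·pyridine, pyridine, THF, 0 °C to rt
Reagents that add atoms: none
Why: Fluoride cleavage of the α-silyloxy ketone under weakly acidic conditions releases the C9 hydroxyl without base, so the α-ketol, the β,γ-unsaturated ketone and the angelate should survive.

**Compound list**

1 | (R)-4-[(tert-butyldimethylsilyl)oxy]cyclohex-2-en-1-one | O=C1C=C[C@H](O[Si](C)(C)C(C)(C)C)CC1 | starting material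
2 | (R)-4-[(tert-butyldimethylsilyl)oxy]-2-iodocyclohex-2-en-1-one | O=C1C(I)=C[C@H](O[Si](C)(C)C(C)(C)C)CC1 | intermediate
3 | (R)-4-[(tert-butyldimethylsilyl)oxy]-2-methylcyclohex-2-en-1-one | O=C1C(C)=C[C@H](O[Si](C)(C)C(C)(C)C)CC1 | intermediate
4 | 1-bromo-3-methylbut-2-ene | CC(C)=CCBr | starting material
5 | lithium (3R,4R)-4-[(tert-butyldimethylsilyl)oxy]-2,3-dimethylcyclohex-1-en-1-olate (not isolated) | [Li+].[O-]C1=C(C)[C@@H](C)[C@H](O[Si](C)(C)C(C)(C)C)CC1 | intermediate
6 | (2R,3R,4R)-4-[(tert-butyldimethylsilyl)oxy]-2,3-dimethyl-2-(3-methylbut-2-en-1-yl)cyclohexan-1-one | CC(C)=CC[C@@]1(C)C(=O)CC[C@@H](O[Si](C)(C)C(C)(C)C)[C@@H]1C | intermediate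
7 | potassium enolate of 6 (not isolated) | [K+].CC(C)=CC[C@@]1(C)C([O-])=CC[C@@H](O[Si](C)(C)C(C)(C)C)[C@@H]1C | intermediate
8 | (4R,5R,6R)-4-[(tert-butyldimethylsilyl)oxy]-5,6-dimethyl-6-(3-methylbut-2-en-1-yl)cyclohex-1-en-1-yl trifluoromethanesulfonate | CC(C)=CC[C@@]1(C)C(OS(=O)(=O)C(F)(F)F)=CC[C@@H](O[Si](C)(C)C(C)(C)C)[C@@H]1C | intermediate
9 | tert-butyl{[(1R,5S,6R)-5,6-dimethyl-5-(3-methylbut-2-en-1-yl)cyclohex-3-en-1-yl]oxy}dimethylsilane | CC(C)=CC[C@@]1(C)C=CC[C@@H](O[Si](C)(C)C(C)(C)C)[C@@H]1C | intermediate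
10 | (1R,5S,6R)-5,6-dimethyl-5-(3-methylbut-2-en-1-yl)cyclohex-3-en-1-ol | CC(C)=CC[C@@]1(C)C=CC[C@@H](O)[C@@H]1C | intermediate
11 | (5S,6R)-5,6-dimethyl-5-(3-methylbut-2-en-1-yl)cyclohex-3-en-1-one | CC(C)=CC[C@@]1(C)C=CCC(=O)[C@@H]1C | intermediate
12 | ethyl glyoxylate | CCOC(=O)C=O | starting material
13 | ethyl (2R,3R)-3-{[(1S,6R)-1,6-dimethyl-5-oxocyclohex-2-en-1-yl]methyl}-2-hydroxy-4-methylpent-4-enoate | C=C(C)[C@H]([C@@H](O)C(=O)OCC)C[C@@]1(C)C=CCC(=O)[C@@H]1C | intermediate
14 | ethyl (2R,3R)-3-{[(1S,6R)-1,6-dimethyl-5-oxocyclohex-2-en-1-yl]methyl}-4-methyl-2-[(triethylsilyl)oxy]pent-4-enoate (not isolated) | C=C(C)[C@H]([C@@H](O[Si](CC)(CC)CC)C(=O)OCC)C[C@@]1(C)C=CCC(=O)[C@@H]1C | intermediate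
15 | ethyl (2R,3R)-3-{[(1S,6R)-5-[(tert-butyldimethylsilyl)oxy]-1,6-dimethylcyclohexa-2,4-dien-1-yl]methyl}-4-methyl-2-[(triethylsilyl)oxy]pent-4-enoate | C=C(C)[C@H]([C@@H](O[Si](CC)(CC)CC)C(=O)OCC)C[C@@]1(C)C=CC=C(O[Si](C)(C)C(C)(C)C)[C@@H]1C | intermediate
16 | (2R,3R)-3-{[(1S,6R)-5-[(tert-butyldimethylsilyl)oxy]-1,6-dimethylcyclohexa-2,4-dien-1-yl]methyl}-4-methyl-2-[(triethylsilyl)oxy]pent-4-enal | C=C(C)[C@H]([C@@H](O[Si](CC)(CC)CC)C=O)C[C@@]1(C)C=CC=C(O[Si](C)(C)C(C)(C)C)[C@@H]1C | intermediate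
17 | 9β-[(tert-butyldimethylsilyl)oxy]-8α-[(triethylsilyl)oxy]-10βH-eremophila-1,11-dien-3-one | C=C(C)[C@H]1C[C@@]2(C)[C@H](C=CC(=O)[C@@H]2C)[C@@H](O[Si](C)(C)C(C)(C)C)[C@@H]1O[Si](CC)(CC)CC | intermediate
18 | 9β-[(tert-butyldimethylsilyl)oxy]-8α-[(triethylsilyl)oxy]-10βH-eremophil-11-en-3-one (not isolated) | C=C(C)[C@H]1C[C@@]2(C)[C@H](CCC(=O)[C@@H]2C)[C@@H](O[Si](C)(C)C(C)(C)C)[C@@H]1O[Si](CC)(CC)CC | intermediate
19 | 9β-[(tert-butyldimethylsilyl)oxy]-8α-[(triethylsilyl)oxy]-10βH-eremophil-11-en-3α-ol | C=C(C)[C@H]1C[C@@]2(C)[C@H](CC[C@@H](O)[C@@H]2C)[C@@H](O[Si](C)(C)C(C)(C)C)[C@@H]1O[Si](CC)(CC)CC | intermediate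
20 | (R)-pent-4-en-2-ol | C=CC[C@@H](C)O | starting material
21 | angelic acid [(Z)-2-methylbut-2-enoic acid] | OC(=O)/C(C)=C\C | starting material
22 | (Z)-2-methylbut-2-enoic 2,4,6-trichlorobenzoic anhydride (not isolated) | O=C(OC(=O)/C(C)=C\C)c1c(Cl)cc(Cl)cc1Cl | intermediate
23 | (R)-pent-4-en-2-yl (Z)-2-methylbut-2-enoate | C=CC[C@@H](C)OC(=O)/C(C)=C\C | intermediate
24 | acrylic acid | C=CC(=O)O | starting material
25 | (2E,5R)-5-{[(Z)-2-methylbut-2-enoyl]oxy}hex-2-enoic acid | OC(=O)/C=C/C[C@@H](C)OC(=O)/C(C)=C\C | intermediate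
26 | O-acylisourea from 25 and N,N′-diisopropylcarbodiimide (not isolated) | CC(C)N=C(NC(C)C)OC(=O)/C=C/C[C@@H](C)OC(=O)/C(C)=C\C | intermediate
27 | 9β-[(tert-butyldimethylsilyl)oxy]-8α-[(triethylsilyl)oxy]-10βH-eremophil-11-en-3α-yl (2E,5R)-5-{[(Z)-2-methylbut-2-enoyl]oxy}hex-2-enoate | C=C(C)[C@H]1C[C@@]2(C)[C@H](CC[C@@H](OC(=O)/C=C/C[C@@H](C)OC(=O)/C(C)=C\C)[C@@H]2C)[C@@H](O[Si](C)(C)C(C)(C)C)[C@@H]1O[Si](CC)(CC)CC | intermediate
28 | 9β-[(tert-butyldimethylsilyl)oxy]-8α-hydroxy-10βH-eremophil-11-en-3α-yl (2E,5R)-5-{[(Z)-2-methylbut-2-enoyl]oxy}hex-2-enoate | C=C(C)[C@H]1C[C@@]2(C)[C@H](CC[C@@H](OC(=O)/C=C/C[C@@H](C)OC(=O)/C(C)=C\C)[C@@H]2C)[C@@H](O[Si](C)(C)C(C)(C)C)[C@@H]1O | intermediate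
29 | 9β-[(tert-butyldimethylsilyl)oxy]-8-oxo-10βH-eremophil-11-en-3α-yl (2E,5R)-5-{[(Z)-2-methylbut-2-enoyl]oxy}hex-2-enoate | C=C(C)[C@H]1C[C@@]2(C)[C@H](CC[C@@H](OC(=O)/C=C/C[C@@H](C)OC(=O)/C(C)=C\C)[C@@H]2C)[C@@H](O[Si](C)(C)C(C)(C)C)C1=O | intermediate
30 | 9β-hydroxy-8-oxo-10βH-eremophil-11-en-3α-yl (2E,5R)-5-{[(Z)-2-methylbut-2-enoyl]oxy}hex-2-enoate (CNP0210874.1) | C=C(C)[C@H]1C[C@@]2(C)[C@H](CC[C@@H](OC(=O)/C=C/C[C@@H](C)OC(=O)/C(C)=C\C)[C@@H]2C)[C@@H](O)C1=O | target

**Step count and risks**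

Total step count: 18. Longest linear sequence: 16 steps (steps 1–12 and 15–18, from 1).

Steps most likely to fail:

Step 8. The exo/endo preference of the ene transition state may be too weak to relay the catalyst-controlled carbinol centre to the allylic carbon (future C7), and the Lewis acid may conjugate the β,γ-enone or trigger aldol-type attack of glyoxylate. The fallback replaces catalyst control by a covalently bound auxiliary in a chelated transition state. It sets out from 11: trans-2-phenylcyclohexyl glyoxylate and SnCl4 (CH2Cl2, −78 °C; auxiliary enantiomer chosen for 2R,3R) should give the auxiliary ester of 13, trans-2-phenylcyclohexyl (2R,3R)-3-{[(1S,6R)-1,6-dimethyl-5-oxocyclohex-2-en-1-yl]methyl}-2-hydroxy-4-methylpent-4-enoate F1. Silylation as in step 9 should give trans-2-phenylcyclohexyl (2R,3R)-3-{[(1S,6R)-5-[(tert-butyldimethylsilyl)oxy]-1,6-dimethylcyclohexa-2,4-dien-1-yl]methyl}-4-methyl-2-[(triethylsilyl)oxy]pent-4-enoate F2. i-Bu2AlH (CH2Cl2, −78 °C) then cleaves the auxiliary ester reductively, and the route is rejoined at aldehyde 16.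

Step 11. The activated aldehyde may be intercepted by the isopropenyl alkene (Prins-type closure), the dienol ether may be protodesilylated before the C–C bond forms, or the facial selectivity at C9 may be low.

Step 12. The ketone reduction may give part of the axial 3β-alcohol, or the strongly basic medium may cause silyl migration or over-reduction. The fallback separates the two reductions and sets C3 by inversion. It sets out from 17: [(Ph3P)CuH]6 (benzene, rt) should give the saturated ketone 18, now isolated. LiBH(s-Bu)3 (THF, −78 °C) should attack from the equatorial side to give the axial alcohol 9β-[(tert-butyldimethylsilyl)oxy]-8α-[(triethylsilyl)oxy]-10βH-eremophil-11-en-3β-ol F3. A Mitsunobu reaction with acid 25 (PPh3, diisopropyl azodicarboxylate, toluene, 0 °C) should invert C3 and rejoin the route at ester 27.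

Further compounds
F1 | step 8 | trans-2-phenylcyclohexyl (2R,3R)-3-{[(1S,6R)-1,6-dimethyl-5-oxocyclohex-2-en-1-yl]methyl}-2-hydroxy-4-methylpent-4-enoate (hand of the auxiliary not drawn here or in F2) | C=C(C)[C@H]([C@@H](O)C(=O)OC1CCCCC1c1ccccc1)C[C@@]2(C)C=CCC(=O)[C@@H]2C
F2 | step 8 | trans-2-phenylcyclohexyl (2R,3R)-3-{[(1S,6R)-5-[(tert-butyldimethylsilyl)oxy]-1,6-dimethylcyclohexa-2,4-dien-1-yl]methyl}-4-methyl-2-[(triethylsilyl)oxy]pent-4-enoate | C=C(C)[C@H]([C@@H](O[Si](CC)(CC)CC)C(=O)OC1CCCCC1c1ccccc1)C[C@@]2(C)C=CC=C(O[Si](C)(C)C(C)(C)C)[C@@H]2C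
F3 | step 12 | 9β-[(tert-butyldimethylsilyl)oxy]-8α-[(triethylsilyl)oxy]-10βH-eremophil-11-en-3β-ol | C=C(C)[C@H]1C[C@@]2(C)[C@H](CC[C@H](O)[C@@H]2C)[C@@H](O[Si](C)(C)C(C)(C)C)[C@@H]1O[Si](CC)(CC)CC
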